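**Retrosynthetic overview**
1. Target 24 ← Schenck ene reaction of isopropylidene ketone 23 ← angelate on O3 of diol 20 ← acetone aldol and dehydration at C7 of trans-decalone 13 ← O4-directed hydrogenation of the 5-en-8-one 12.
2. The strategy rests on ring B (C5–C10): its carbonyl carbon C8 sits between C7 and the methylene C9 on the quaternary C10. C8 can therefore come from CO, and ring B from a ring A vinylcyclopropane 10 in which C9 bridges C5 and C10 and C6=C7 is a vinyl group on C5; the [5+1] carbonylation forms C8–C9 and C7–C8.
3. 10 ← O4-directed Simmons–Smith reaction of dienol 8 (sets C10) ← Stille vinylation of iodide 6 ← MeLi addition to iodoenone 5 (sets C4) ← silyloxy enone 4 ← acetoxylation and lipase resolution of 3-methylcyclohexenone 1 (sets C3).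
4. Ring order: ring A is bought with 1; the cyclopropane is fused to it in step 7 and opened with CO to ring B in step 8.

Key step: step 8

Convention: eudesmane numbering is used for all bicyclic compounds (ring A: C1–C5 and C10; ring B: C5–C10); α is the face of the C4 hydroxyl, β the face of the C10 methyl.
Assumption: the lipase is taken to hydrolyse the (R)-acetate of 2 faster; if screening showed the opposite preference, the recovered (R)-acetate would be cleaved with the same enzyme at longer time to the same alcohol 3.

**Step 1**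
Reactants: 1 3-methylcyclohex-2-en-1-one
Product: 2 (±)-6-acetoxy-3-methylcyclohex-2-en-1-one
Conditions: Mn(OAc)3 (3 equiv), benzene, reflux (Dean–Stark)
Reagents that add atoms: manganese triacetate Mn(OAc)3, CC(=O)[O-].CC(=O)[O-].CC(=O)[O-].[Mn+3]
Why: α′-acetoxylation of an enone by Mn(OAc)3 should put the acetate on the saturated α′ carbon through the manganese enolate, leaving the γ position alone, and gives the racemate that step 2 resolves.

**Step 2**
Reactants: 2 (±)-6-acetoxy-3-methylcyclohex-2-en-1-one
Product: 3 (R)-6-hydroxy-3-methylcyclohex-2-en-1-one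
Conditions: lipase (Amano PS, Burkholderia cepacia), pH 7 phosphate buffer/MTBE, 30 °C, stopped near 50 % conversion
Reagents that add atoms: none
Why: lipase-catalysed enantioselective hydrolysis (kinetic resolution) of the α′-acetoxy enone should release the (R)-alcohol under neutral conditions that do not epimerise the acyloin centre, the unreacted (S)-acetate being removed by chromatography, and this sets the future C3.

**Step 3**
Reactants: 3 (R)-6-hydroxy-3-methylcyclohex-2-en-1-one
Product: 4 (R)-6-(tert-butyldimethylsilyloxy)-3-methylcyclohex-2-en-1-one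
Conditions: TBSCl, imidazole, DMF, rt
Reagents that add atoms: tert-butyldimethylsilyl chloride, CC(C)(C)[Si](C)(C)Cl
Why: standard silylation of a secondary alcohol with imidazole as a mild base should protect O3 without enolising the neighbouring ketone.

**Step 4**
Reactants: 4 (R)-6-(tert-butyldimethylsilyloxy)-3-methylcyclohex-2-en-1-one
Product: 5 (R)-6-(tert-butyldimethylsilyloxy)-2-iodo-3-methylcyclohex-2-en-1-one
Conditions: I2 (2 equiv), pyridine/CH2Cl2, DMAP (cat.), rt, dark
Reagents that add atoms: iodine, II
Why: α-iodination of an enone by amine conjugate addition, iodination of the resulting enolate and elimination should place iodine on the α carbon (future C5) without touching the silyloxy-bearing centre.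

**Step 5**
Reactants: 5 (R)-6-(tert-butyldimethylsilyloxy)-2-iodo-3-methylcyclohex-2-en-1-one
Product: 6 (1R,6R)-6-(tert-butyldimethylsilyloxy)-2-iodo-1,3-dimethylcyclohex-2-en-1-ol (hydroxyl cis to the silyloxy group)
Conditions: MeLi, Et2O/THF, −78 °C; then H2O
Reagents that add atoms: methyllithium, [Li]C
Why: 1,2-addition of MeLi to the enone carbonyl is faster than iodine–lithium exchange at −78 °C and, by Felkin–Anh control, should occur anti to the bulky, non-chelating silyloxy group, so the new C4 carbinol carries its hydroxyl cis to O3 (both α).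

**Step 6**
Reactants: 6 (1R,6R)-6-(tert-butyldimethylsilyloxy)-2-iodo-1,3-dimethylcyclohex-2-en-1-ol; 7 tributyl(vinyl)stannane
Product: 8 (1S,6R)-6-(tert-butyldimethylsilyloxy)-1,3-dimethyl-2-vinylcyclohex-2-en-1-ol (hydroxyl cis to the silyloxy group)
Conditions: Pd2(dba)3 (cat.), AsPh3, CuI (cat.), NMP, 50 °C
Reagents that add atoms: tributyl(vinyl)stannane, C=C[Sn](CCCC)(CCCC)CCCC
Why: Stille coupling of the alkenyl iodide at zerovalent palladium, accelerated by AsPh3 and CuI for the hindered tetrasubstituted position, should install the C6=C7 vinyl group and tolerates the free tertiary alcohol and the silyl ether.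

**Step 7**
Reactants: 8 (1S,6R)-6-(tert-butyldimethylsilyloxy)-1,3-dimethyl-2-vinylcyclohex-2-en-1-ol; 9 diiodomethane
Product: 10 3-(tert-butyldimethylsilyloxy)-2,6-dimethyl-1-vinylbicyclo[4.1.0]heptan-2-ol with the cyclopropane CH2 (C9), the C4 hydroxyl and the C3 silyloxy group all on the α face (eudesmane: C9 bridges C5 and C10, vinyl on C5, methyl on C10 β)
Conditions: Et2Zn, CH2I2, CH2Cl2, −10 → 0 °C; aq. NaHCO3/Rochelle salt
Reagents that add atoms: diiodomethane, ICI
Why: in the Furukawa variant of the Simmons–Smith reaction the zinc alkoxide of O4 should deliver the methylene to the adjacent electron-rich tetrasubstituted C5=C10 bond on its own (α) face, which fixes C5 and the quaternary C10 with its methyl β, while the monosubstituted vinyl group, only homoallylic to O4 and twisted out of conjugation, reacts more slowly.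

**Step 8**
Reactants: 10 3-(tert-butyldimethylsilyloxy)-2,6-dimethyl-1-vinylbicyclo[4.1.0]heptan-2-ol (α-cyclopropane); 11 carbon monoxide
Product: 12 3α-(tert-butyldimethylsilyloxy)-4α-hydroxy-4β,10β-dimethyldecal-5-en-8-one
Conditions: [Rh(CO)2Cl]2 (5 mol %), dppp (10 mol %), AgOTf (10 mol %), premixed and AgCl filtered off; CO (0.2 atm in N2), DCE, 85 °C
Reagents that add atoms: carbon monoxide, [C-]#[O+]
Why: Monovalent rhodium binds the vinyl group and inserts into the cyclopropane bond C5–C9, giving a rhodacycle with a σ bond to C9 and a π-allyl over C5–C6–C7; CO then inserts into the Rh–C9 bond and reductive elimination joins the acyl carbon C8 to the allyl terminus C7. The closest known reaction type is the rhodium-catalysed [5+1] carbonylation of vinylcyclopropanes to β,γ-cyclohexenones. Ring B is closed in that reductive elimination from the acyl–allyl rhodacycle, the five atoms C9–C10–C5–C6–C7 taking up the one CO carbon, and the alkene is left at C5=C6. No stereocentre is created, since C10 (set in step 7) is not touched and C5 becomes trigonal. The one selectivity required is that rhodium enters the bond from C5 to the methylene C9 and not the bond from C5 to C10, which is secured because a metal–carbon bond to a CH2 forms far more easily than one to the fully substituted C10. In addition the C9–rhodium intermediate has no β-hydrogen, so diene formation cannot compete, and the neutral medium should keep the β,γ-enone from moving into conjugation or losing the C4 hydroxyl.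

**Step 9**
Reactants: 12 3α-(tert-butyldimethylsilyloxy)-4α-hydroxy-4β,10β-dimethyldecal-5-en-8-one
Product: 13 3α-(tert-butyldimethylsilyloxy)-4α-hydroxy-4β,10β-dimethyl-5α-decalin-8-one (trans-fused)
Conditions: H2 (1 atm), [Ir(cod)(PCy3)(py)]PF6 (5 mol %), CH2Cl2, rt
Reagents that add atoms: none
Why: hydroxyl-directed hydrogenation by the cationic monovalent iridium complex bound to the allylic 4α-hydroxyl should add hydrogen to the α face of C5=C6, which is also the open face because the C4 and C10 methyl groups shield the β side, and so sets the 5α-hydrogen of the trans ring fusion.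

**Step 10**
Reactants: 13 3α-(tert-butyldimethylsilyloxy)-4α-hydroxy-4β,10β-dimethyl-5α-decalin-8-one
Product: 14 3α-(tert-butyldimethylsilyloxy)-4β,10β-dimethyl-4α-(trimethylsilyloxy)-5α-decalin-8-one
Conditions: N-(trimethylsilyl)imidazole, CH2Cl2, rt
Reagents that add atoms: N-(trimethylsilyl)imidazole, C[Si](C)(C)n1ccnc1
Why: silyl transfer from N-(trimethylsilyl)imidazole should cap the hindered tertiary O4 without enolising the ketone, so that only the aldol hydroxyl can be activated in step 12.

**Step 11**
Reactants: 14 3α-(tert-butyldimethylsilyloxy)-4β,10β-dimethyl-4α-(trimethylsilyloxy)-5α-decalin-8-one; 15 acetone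
Product: 17 3α-(tert-butyldimethylsilyloxy)-7-(2-hydroxypropan-2-yl)-4β,10β-dimethyl-4α-(trimethylsilyloxy)-5α-decalin-8-one (C7 epimers), via lithium enolate 16 (not isolated)
Conditions: LDA, THF, −78 °C; acetone; AcOH, −78 °C
Reagents that add atoms: acetone, CC(C)=O
Why: kinetic deprotonation should occur at C7 and not at the neopentyl C9 next to the quaternary C10 (the known preference of such β-angular decalones), the enolate then adds to acetone in an aldol reaction that is quenched cold to prevent retro-aldol, and the C7 configuration is immaterial because step 12 removes it.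

**Step 12**
Reactants: 17 3α-(tert-butyldimethylsilyloxy)-7-(2-hydroxypropan-2-yl)-4β,10β-dimethyl-4α-(trimethylsilyloxy)-5α-decalin-8-one
Product: 19 3α-(tert-butyldimethylsilyloxy)-4α-(trimethylsilyloxy)eudesm-7(11)-en-8-one, via tertiary mesylate 18 (not isolated)
Conditions: MsCl, Et3N, CH2Cl2, 0 °C; then DBU, rt
Reagents that add atoms: none
Why: sulfene-type mesylation of the only free hydroxyl and E1cB elimination through the C7 enolate should give the conjugated tetrasubstituted isopropylidene ketone, DBU also converting any isopropenyl isomer into this thermodynamic enone.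

**Step 13**
Reactants: 19 3α-(tert-butyldimethylsilyloxy)-4α-(trimethylsilyloxy)eudesm-7(11)-en-8-one
Product: 20 3α,4α-dihydroxyeudesm-7(11)-en-8-one
Conditions: HF·pyridine, pyridine, THF, 0 °C → rt
Reagents that add atoms: none
Why: fluoride-driven cleavage of both silyl ethers under pyridine-buffered conditions should free the cis-diol without dehydrating the tertiary alcohol or disturbing the enone.

**Step 14**
Reactants: 20 3α,4α-dihydroxyeudesm-7(11)-en-8-one; 21 angelic acid
Product: 23 3α-angeloyloxy-4α-hydroxyeudesm-7(11)-en-8-one, via mixed anhydride 22 (not isolated)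
Conditions: 21, 2,4,6-trichlorobenzoyl chloride, Et3N, toluene, rt; then 20, 75 °C
Reagents that add atoms: angelic acid, C/C=C(/C)C(=O)O
Why: Yamaguchi-type acylation through the preformed mixed anhydride, run without a nucleophilic catalyst, should keep the Z geometry of the angeloyl group and esterify only the secondary O3, the tertiary O4 being too hindered to react.

**Step 15**
Reactants: 23 3α-angeloyloxy-4α-hydroxyeudesm-7(11)-en-8-one
Product: 24 3α-angeloyloxy-4α-hydroxy-11-hydroperoxyeudesm-6-en-8-one (target, CNP0161122.2)
Conditions: O2, hν (visible), tetraphenylporphyrin (cat.), CH2Cl2, 0 °C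
Reagents that add atoms: oxygen, O=O
Why: the Schenck ene reaction of singlet oxygen with an s-cis isopropylidene ketone should follow the known geminal selectivity, oxygen bonding to C11 and the axial C6 hydrogen on the group geminal to the carbonyl being removed so that the alkene shifts to C6=C7 in conjugation, with no new stereocentre and with the electron-poor trisubstituted angelate alkene reacting much more slowly.

**Compound list**
1 | 3-methylcyclohex-2-en-1-one | CC1=CC(=O)CCC1 | starting material
2 | (±)-6-acetoxy-3-methylcyclohex-2-en-1-one | CC(=O)OC1CCC(C)=CC1=O | intermediate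
3 | (R)-6-hydroxy-3-methylcyclohex-2-en-1-one | O[C@@H]1CCC(C)=CC1=O | intermediate
4 | (R)-6-(tert-butyldimethylsilyloxy)-3-methylcyclohex-2-en-1-one | CC(C)(C)[Si](C)(C)O[C@@H]1CCC(C)=CC1=O | intermediate
5 | (R)-6-(tert-butyldimethylsilyloxy)-2-iodo-3-methylcyclohex-2-en-1-one | CC(C)(C)[Si](C)(C)O[C@@H]1CCC(C)=C(I)C1=O | intermediate
6 | (1R,6R)-6-(tert-butyldimethylsilyloxy)-2-iodo-1,3-dimethylcyclohex-2-en-1-ol | CC(C)(C)[Si](C)(C)O[C@@H]1CCC(C)=C(I)[C@]1(C)O | intermediate
7 | tributyl(vinyl)stannane | C=C[Sn](CCCC)(CCCC)CCCC | starting material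
8 | (1S,6R)-6-(tert-butyldimethylsilyloxy)-1,3-dimethyl-2-vinylcyclohex-2-en-1-ol | CC(C)(C)[Si](C)(C)O[C@@H]1CCC(C)=C(C=C)[C@]1(C)O | intermediate
9 | diiodomethane | ICI | starting material
10 | 3-(tert-butyldimethylsilyloxy)-2,6-dimethyl-1-vinylbicyclo[4.1.0]heptan-2-ol, cyclopropane CH2, hydroxyl and silyloxy group on the α face | CC(C)(C)[Si](C)(C)O[C@@H]1CC[C@]2(C)C[C@]2(C=C)[C@]1(C)O | intermediate
11 | carbon monoxide | [C-]#[O+] | starting material
12 | 3α-(tert-butyldimethylsilyloxy)-4α-hydroxy-4β,10β-dimethyldecal-5-en-8-one | CC(C)(C)[Si](C)(C)O[C@@H]1CC[C@]2(C)CC(=O)CC=C2[C@]1(C)O | intermediate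
13 | 3α-(tert-butyldimethylsilyloxy)-4α-hydroxy-4β,10β-dimethyl-5α-decalin-8-one | CC(C)(C)[Si](C)(C)O[C@@H]1CC[C@]2(C)CC(=O)CC[C@H]2[C@]1(C)O | intermediate
14 | 3α-(tert-butyldimethylsilyloxy)-4β,10β-dimethyl-4α-(trimethylsilyloxy)-5α-decalin-8-one | CC(C)(C)[Si](C)(C)O[C@@H]1CC[C@]2(C)CC(=O)CC[C@H]2[C@]1(C)O[Si](C)(C)C | intermediate
15 | acetone | CC(C)=O | starting material
16 | lithium C7–C8 enolate of 14 | CC(C)(C)[Si](C)(C)O[C@@H]1CC[C@]2(C)CC(O[Li])=CC[C@H]2[C@]1(C)O[Si](C)(C)C | intermediate
17 | 3α-(tert-butyldimethylsilyloxy)-7-(2-hydroxypropan-2-yl)-4β,10β-dimethyl-4α-(trimethylsilyloxy)-5α-decalin-8-one (C7 epimers) | CC(C)(C)[Si](C)(C)O[C@@H]1CC[C@]2(C)CC(=O)C(C(C)(C)O)C[C@H]2[C@]1(C)O[Si](C)(C)C | intermediate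
18 | C11 methanesulfonate of 17 | CC(C)(C)[Si](C)(C)O[C@@H]1CC[C@]2(C)CC(=O)C(C(C)(C)OS(C)(=O)=O)C[C@H]2[C@]1(C)O[Si](C)(C)C | intermediate
19 | 3α-(tert-butyldimethylsilyloxy)-4α-(trimethylsilyloxy)eudesm-7(11)-en-8-one | CC(C)(C)[Si](C)(C)O[C@@H]1CC[C@]2(C)CC(=O)C(=C(C)C)C[C@H]2[C@]1(C)O[Si](C)(C)C | intermediate
20 | 3α,4α-dihydroxyeudesm-7(11)-en-8-one | O[C@@H]1CC[C@]2(C)CC(=O)C(=C(C)C)C[C@H]2[C@]1(C)O | intermediate
21 | angelic acid, (Z)-2-methylbut-2-enoic acid | C/C=C(/C)C(=O)O | starting material
22 | angelic 2,4,6-trichlorobenzoic anhydride | C/C=C(/C)C(=O)OC(=O)c1c(Cl)cc(Cl)cc1Cl | intermediate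
23 | 3α-angeloyloxy-4α-hydroxyeudesm-7(11)-en-8-one | C/C=C(/C)C(=O)O[C@@H]1CC[C@]2(C)CC(=O)C(=C(C)C)C[C@H]2[C@]1(C)O | intermediate
24 | 3α-angeloyloxy-4α-hydroxy-11-hydroperoxyeudesm-6-en-8-one (CNP0161122.2) | C/C=C(/C)C(=O)O[C@@H]1CC[C@]2(C)CC(=O)C(C(C)(C)OO)=C[C@H]2[C@]1(C)O | target

**Step count**
Total: 15 steps. Longest linear sequence: 15 steps (1 → 24).

**Steps most likely to fail**

Step 8. Rhodium may insert only slowly into the fully substituted vinylcyclopropane, the cationic metal may ionise the tertiary cyclopropylcarbinol, or the β,γ-enone may drift into conjugation. The fallback replaces the catalytic rhodium cycle with the stoichiometric iron-mediated photochemical carbonylation of alkenylcyclopropanes. Setting out from 10, irradiation with Fe(CO)5 under CO (1 atm) in isopropanol should pass through a neutral σ-alkyl π-allyl acyl iron carbonyl complex that collapses to the same β,γ-enone, so the detour returns to the route at 12; no new compound is isolated (F0).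

Step 7. Methylene transfer may go to the vinyl group or stall at the hindered tetrasubstituted C5=C10 bond, and zinc iodide may ionise the tertiary allylic alcohol. The fallback builds the cyclopropane before the vinyl group exists. Setting out from 6, Stille coupling with (tributylstannyl)methanol (Pd(PPh3)4, dioxane, 90 °C) should give the hydroxymethyl diol F1, whose single alkene is now flanked by two directing hydroxyls. Et2Zn/CH2I2 (CH2Cl2, 0 °C) should then give the cyclopropyl diol F2 with the methylene on the face of the tertiary alkoxide. Dess–Martin periodinane (NaHCO3, CH2Cl2) oxidises only the primary alcohol to the cyclopropanecarbaldehyde F3. Wittig methylenation (Ph3PCH3Br, KOtBu, THF, 0 °C) returns to the route at 10.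

Step 14. The angeloyl unit may isomerise from Z to E (tiglate) during activation, and the axial, neopentyl-like C3 hydroxyl may acylate slowly. The fallback makes the Z alkene after the ester bond. Setting out from 20, esterification with 2-[bis(2,2,2-trifluoroethoxy)phosphoryl]propanoic acid (DCC, DMAP, CH2Cl2) should give the phosphonate ester F4. Still–Gennari olefination with acetaldehyde (KHMDS, 18-crown-6, THF, −78 °C) should then form the (Z)-2-methylbut-2-enoate and return to the route at 23.

**Further compounds**
F0 | step 8 | none | none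
F1 | step 7 | (1S,6R)-6-(tert-butyldimethylsilyloxy)-2-(hydroxymethyl)-1,3-dimethylcyclohex-2-en-1-ol | CC(C)(C)[Si](C)(C)O[C@@H]1CCC(C)=C(CO)[C@]1(C)O
F2 | step 7 | 3-(tert-butyldimethylsilyloxy)-1-(hydroxymethyl)-2,6-dimethylbicyclo[4.1.0]heptan-2-ol, cyclopropane CH2 on the α face | CC(C)(C)[Si](C)(C)O[C@@H]1CC[C@]2(C)C[C@]2(CO)[C@]1(C)O
F3 | step 7 | 4-(tert-butyldimethylsilyloxy)-5-hydroxy-1,5-dimethylbicyclo[4.1.0]heptane-6-carbaldehyde, cyclopropane CH2 on the α face | CC(C)(C)[Si](C)(C)O[C@@H]1CC[C@]2(C)C[C@]2(C=O)[C@]1(C)O
F4 | step 14 | 3α-{2-[bis(2,2,2-trifluoroethoxy)phosphoryl]propanoyloxy}-4α-hydroxyeudesm-7(11)-en-8-one | CC(C(=O)O[C@@H]1CC[C@]2(C)CC(=O)C(=C(C)C)C[C@H]2[C@]1(C)O)P(=O)(OCC(F)(F)F)OCC(F)(F)F
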